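**Retrosynthetic overview**

Labels: ring A = formyl-bearing arene, ring B = its dihydrofuran (O1, C2, C3; CHO on C5); ring C = central arene, ring D = its dihydrofuran (O1', C2', C3'; C4' bonded to C3, OH on C6'); ring E = 3,5-dihydroxyphenyl on C3'; rings G and G' = 4-hydroxyphenyl on C2 and C2'.
Feature and key disconnection: C2 and C2', the carbons bonded to O1 and O1', each carry a 4-hydroxyphenyl ring, so ring B and ring D are each the oxa-conjugate adduct of a p-quinone methide that is the tautomer of a 4-hydroxystilbene; cutting O1–C2 and O1'–C2' and returning the C3 and C3' hydrogens to the ring G and G' hydroxyls gives an achiral bis(triarylethylene) isomer of the target.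
Precursor assembly: its hexakis(triisopropylsilyl) ether is built on ring C by two enol triflate Suzuki couplings, first C3'–ring E (boronate from 5-bromoresorcinol), then C3–ring A (boronate from 3-bromo-4-hydroxybenzaldehyde, formyl group left unprotected).
Ketones behind the triflates: the C3' aryl benzyl ketone by Friedel–Crafts acylation of 5-bromoresorcinol (ring C) with (4-hydroxyphenyl)acetic acid at the future C3a'; the C3 ketone by bromine–lithium exchange at the future C4' and Weinreb acylation.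
Ring order: rings A, C, E, G and G' are bought as arenes; rings B and D close together in the last step, which also sets C2, C3, C2' and C3' (all R, both rings trans).

Key step: step 14

Remarks on the chemistry (TIPS = triisopropylsilyl):
- Assumption: both potassium enolates are taken to form with the Z geometry usual for aryl benzyl ketones, so the enol triflates and the alkenes made from them are drawn as single geometric isomers; a mixture would serve equally, because the geometry disappears in the quinone methides.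
- Assumption: which antipode of the phosphoric acid gives the 3R,3'R series cannot be predicted with confidence; whichever one delivers that series is taken in step 14.
- Assumption: the order of the two ring closures in step 14 is not known; it is written with ring B first, and either order converges on the same product.

**Route**

Step 1
Reactants: 1 5-bromoresorcinol; 2 (4-hydroxyphenyl)acetic acid
Product: 3 1-(2-bromo-4,6-dihydroxyphenyl)-2-(4-hydroxyphenyl)ethan-1-one
Conditions: BF3·OEt2 (as solvent), 85 °C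
Reagents that add atoms: none
Why: Friedel–Crafts C-acylation of a resorcinol by an arylacetic acid under BF3 activation, the standard route to 2,4-dihydroxydeoxybenzoins, should take place at C4 of 1 (para to one hydroxyl and ortho to the other, as with other 5-substituted resorcinols), while the less nucleophilic monophenol ring of 2 is left alone.

Step 2
Reactants: 3 1-(2-bromo-4,6-dihydroxyphenyl)-2-(4-hydroxyphenyl)ethan-1-one
Product: 4 1-[2-bromo-4,6-bis(triisopropylsilyloxy)phenyl]-2-[4-(triisopropylsilyloxy)phenyl]ethan-1-one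
Conditions: i-Pr3SiCl, imidazole, 4-(dimethylamino)pyridine (cat.), DMF, 50 °C
Reagents that add atoms: triisopropylsilyl chloride, CC(C)[Si](Cl)(C(C)C)C(C)C
Why: Phenol silylation with the chloride and imidazole (not the silyl triflate, so the benzylic ketone is not enol-silylated) should give triisopropylsilyl ethers that withstand the later enolate, organolithium and aqueous phosphate conditions and are too bulky to migrate between oxygens.

Step 3
Reactants: 4 1-[2-bromo-4,6-bis(triisopropylsilyloxy)phenyl]-2-[4-(triisopropylsilyloxy)phenyl]ethan-1-one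
Product: 6 (Z)-1-[2-bromo-4,6-bis(triisopropylsilyloxy)phenyl]-2-[4-(triisopropylsilyloxy)phenyl]ethenyl trifluoromethanesulfonate, via potassium enolate 5 (not isolated)
Conditions: KN(SiMe3)2, THF, −78 °C; then PhNTf2, −78 → 0 °C
Reagents that add atoms: N-phenylbis(trifluoromethanesulfonimide), O=S(=O)(N(c1ccccc1)S(=O)(=O)C(F)(F)F)C(F)(F)F
Why: Deprotonation of the doubly activated benzylic methylene and O-sulfonylation of the potassium enolate with PhNTf2 is the standard enol triflate synthesis, and the silyl group on the flanking oxygen should stay in place at −78 °C.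

Step 4
Reactants: 1 5-bromoresorcinol
Product: 7 1-bromo-3,5-bis(triisopropylsilyloxy)benzene
Conditions: i-Pr3SiCl, imidazole, DMF, rt
Reagents that add atoms: triisopropylsilyl chloride, CC(C)[Si](Cl)(C(C)C)C(C)C
Why: Routine silylation of two unhindered phenols gives the protected ring E bromide.

Step 5
Reactants: 7 1-bromo-3,5-bis(triisopropylsilyloxy)benzene
Product: 8 2-[3,5-bis(triisopropylsilyloxy)phenyl]-4,4,5,5-tetramethyl-1,3,2-dioxaborolane
Conditions: B2pin2, KOAc, PdCl2(dppf) (cat.; dppf = 1,1'-bis(diphenylphosphino)ferrocene), 1,4-dioxane, 90 °C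
Reagents that add atoms: bis(pinacolato)diboron, CC1(C)OB(OC1(C)C)B1OC(C)(C)C(C)(C)O1
Why: Miyaura borylation of an unhindered aryl bromide under acetate conditions leaves the aryl silyl ethers untouched.

Step 6
Reactants: 6 (Z)-1-[2-bromo-4,6-bis(triisopropylsilyloxy)phenyl]-2-[4-(triisopropylsilyloxy)phenyl]ethenyl trifluoromethanesulfonate; 8 2-[3,5-bis(triisopropylsilyloxy)phenyl]-4,4,5,5-tetramethyl-1,3,2-dioxaborolane
Product: 9 (E)-1-[2-bromo-4,6-bis(triisopropylsilyloxy)phenyl]-1-[3,5-bis(triisopropylsilyloxy)phenyl]-2-[4-(triisopropylsilyloxy)phenyl]ethene (ring C trans to ring G')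
Conditions: Pd(PPh3)4 (cat.), K3PO4, 1,4-dioxane/H2O, 60 °C, 8 in slight excess only
Reagents that add atoms: none
Why: Suzuki–Miyaura coupling of an enol triflate proceeds with retention of alkene geometry, and oxidative addition of zerovalent palladium to the enol triflate should be much faster with a triphenylphosphine catalyst at this temperature than to the ortho-substituted aryl bromide, which is thus kept for step 9.

Step 7
Reactants: 2 (4-hydroxyphenyl)acetic acid
Product: 10 2-(4-hydroxyphenyl)-N-methoxy-N-methylacetamide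
Conditions: MeNH(OMe)·HCl, EDC·HCl, 1-hydroxybenzotriazole, N-methylmorpholine, CH2Cl2/DMF, 0 °C → rt
Reagents that add atoms: N,O-dimethylhydroxylamine hydrochloride, CNOC.Cl
Why: Carbodiimide amide coupling acylates the hydroxylamine nitrogen much faster than the free phenol and gives the Weinreb amide.

Step 8
Reactants: 10 2-(4-hydroxyphenyl)-N-methoxy-N-methylacetamide
Product: 11 N-methoxy-N-methyl-2-[4-(triisopropylsilyloxy)phenyl]acetamide
Conditions: i-Pr3SiCl, imidazole, DMF, rt
Reagents that add atoms: triisopropylsilyl chloride, CC(C)[Si](Cl)(C(C)C)C(C)C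
Why: Routine phenol silylation removes the only acidic hydroxyl before the organolithium step.

Step 9
Reactants: 9 (E)-1-[2-bromo-4,6-bis(triisopropylsilyloxy)phenyl]-1-[3,5-bis(triisopropylsilyloxy)phenyl]-2-[4-(triisopropylsilyloxy)phenyl]ethene; 11 N-methoxy-N-methyl-2-[4-(triisopropylsilyloxy)phenyl]acetamide
Product: 14 1-{2-[(E)-1-[3,5-bis(triisopropylsilyloxy)phenyl]-2-[4-(triisopropylsilyloxy)phenyl]ethenyl]-3,5-bis(triisopropylsilyloxy)phenyl}-2-[4-(triisopropylsilyloxy)phenyl]ethan-1-one, via aryllithium 12 (not isolated), via tetrahedral lithium adduct 13 (not isolated)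
Conditions: t-BuLi (2.0 equiv), Et2O/THF, −78 °C; then 11, −78 → 0 °C; then H2O
Reagents that add atoms: none
Why: Bromine–lithium exchange is far faster than addition of t-BuLi to the hindered electron-rich alkene and gives an aryllithium with no silyloxy group ortho to it (so no retro-Brook shift), whose addition to the Weinreb amide stops at the chelated tetrahedral adduct that releases the ketone only on quench (Weinreb ketone synthesis).

Step 10
Reactants: 14 the aryl benzyl ketone of step 9
Product: 16 (Z)-1-{2-[(E)-1-[3,5-bis(triisopropylsilyloxy)phenyl]-2-[4-(triisopropylsilyloxy)phenyl]ethenyl]-3,5-bis(triisopropylsilyloxy)phenyl}-2-[4-(triisopropylsilyloxy)phenyl]ethenyl trifluoromethanesulfonate, via potassium enolate 15 (not isolated)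
Conditions: KN(SiMe3)2, THF, −78 °C; then PhNTf2, −78 → 0 °C
Reagents that add atoms: N-phenylbis(trifluoromethanesulfonimide), O=S(=O)(N(c1ccccc1)S(=O)(=O)C(F)(F)F)C(F)(F)F
Why: Same enolate O-triflation as step 3, here at the only acidic position of 14 and with no silyloxy group next to the carbonyl.

Step 11
Reactants: 17 3-bromo-4-hydroxybenzaldehyde
Product: 18 4-hydroxy-3-(4,4,5,5-tetramethyl-1,3,2-dioxaborolan-2-yl)benzaldehyde
Conditions: B2pin2, KOAc, PdCl2(dppf) (cat.), 1,4-dioxane, 85 °C
Reagents that add atoms: bis(pinacolato)diboron, CC1(C)OB(OC1(C)C)B1OC(C)(C)C(C)(C)O1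
Why: Miyaura borylation under weakly basic acetate conditions tolerates both the aldehyde and the free phenol, so ring A needs no protecting group.

Step 12
Reactants: 16 the enol triflate of step 10; 18 4-hydroxy-3-(4,4,5,5-tetramethyl-1,3,2-dioxaborolan-2-yl)benzaldehyde
Product: 19 4-hydroxy-3-[(Z)-1-{2-[(E)-1-[3,5-bis(triisopropylsilyloxy)phenyl]-2-[4-(triisopropylsilyloxy)phenyl]ethenyl]-3,5-bis(triisopropylsilyloxy)phenyl}-2-[4-(triisopropylsilyloxy)phenyl]ethenyl]benzaldehyde
Conditions: Pd(OAc)2 (cat.), 2-dicyclohexylphosphino-2',6'-dimethoxybiphenyl, K3PO4, toluene/H2O, 70 °C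
Reagents that add atoms: none
Why: Suzuki–Miyaura coupling of a 1,2-diarylvinyl triflate with an arylboronate is the established way to triarylethylenes, tolerates the aldehyde and the small free ortho-hydroxyl, and a bulky electron-rich biarylphosphine is chosen for the congested reductive elimination.

Step 13
Reactants: 19 the hexakis(triisopropylsilyl) ether of step 12
Product: 20 4-hydroxy-3-[(Z)-1-{2-[(E)-1-(3,5-dihydroxyphenyl)-2-(4-hydroxyphenyl)ethenyl]-3,5-dihydroxyphenyl}-2-(4-hydroxyphenyl)ethenyl]benzaldehyde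
Conditions: Bu4NF/AcOH (1:1, 7 equiv), THF, 0 °C → rt, argon; isolation without contact with acid
Reagents that add atoms: none
Why: Fluoride cleaves aryl silyl ethers rapidly, and the acetic acid buffer keeps the medium near neutral so that neither phenoxide- nor acid-triggered background cyclisation of the free hydroxystilbenes should set in.

Step 14
Reactants: 20 the unprotected bis(triarylethylene) of step 13
Product: 24 (2R,3R)-3-[(2R,3R)-3-(3,5-dihydroxyphenyl)-6-hydroxy-2-(4-hydroxyphenyl)-2,3-dihydro-1-benzofuran-4-yl]-2-(4-hydroxyphenyl)-2,3-dihydro-1-benzofuran-5-carbaldehyde, via quinone methide 21 (not isolated), via mono-cyclised phenol 22 (not isolated), via quinone methide 23 (not isolated)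
Conditions: 3,3'-bis(2,4,6-triisopropylphenyl)-1,1'-binaphthyl-2,2'-diyl hydrogen phosphate (10 mol%, enantiomer giving the 3R,3'R configuration), CH2Cl2/EtOAc, 4 Å molecular sieves, −20 °C → rt, argon
Reagents that add atoms: none
Why: Proposed new method: the chiral acid should deliver its proton to the diaryl-substituted alkene carbon C3 while its phosphoryl oxygen accepts the hydroxyl proton of ring G, so that the 4-hydroxystilbene unit tautomerises to the p-quinone methide 21, the C7a hydroxyl adds to the exocyclic carbon C2 to give 22, and the same sequence at C3'/C2' through 23 completes the cascade; the closest known reaction types are the chiral phosphoric acid-catalysed hydrofunctionalisation of hydroxystyrenes through quinone methides and the acid-mediated cycloisomerisation of 2-hydroxystilbenes to 2-aryl-2,3-dihydrobenzofurans. Ring B and ring D each close by a 5-exo-trig oxa-conjugate (1,6-) addition of a phenol to a p-quinone methide, forming O1–C2 and O1'–C2'. C3 and C3' are set by the catalyst, either in the enantiofacial proton transfer or, if the tautomerisation is reversible, in the faster ring closure of one hydrogen-bonded quinone methide enantiomer, and C2 and C2' are set by the substrate, each ring closing with the C2 aryl group trans to the C3 aryl group, which is also the more stable arrangement. The cascade needs the same facial sense at both alkenes, which one catalyst can give because the two units have the same constitution around the reacting atoms and the same absolute sense in the target, and an error at one unit ends in a separable diastereomer and not in the enantiomer. It also needs protonation at C3 and C3' and not at C2 and C2', which the substrate secures because the alternative cations (o-quinone methides of ring A or ring C) have no nucleophile placed for a five-membered closure and return to the alkene, and it needs O-attack over attack by the second electron-rich alkene or by ring E, which the five-atom reach of the phenol and the quaternary centre or larger ring demanded by carbon attack should secure. The reaction is run cold and stopped at full conversion so that re-ionisation of the C2–O1 and C2'–O1' bonds, which would erode the enantiomeric purity, stays slow.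

**Compound list**

1 | 5-bromoresorcinol | Oc1cc(O)cc(Br)c1 | starting material
2 | (4-hydroxyphenyl)acetic acid | OC(=O)Cc1ccc(O)cc1 | starting material
3 | 1-(2-bromo-4,6-dihydroxyphenyl)-2-(4-hydroxyphenyl)ethan-1-one | O=C(Cc1ccc(O)cc1)c1c(O)cc(O)cc1Br | intermediate
4 | 1-[2-bromo-4,6-bis(triisopropylsilyloxy)phenyl]-2-[4-(triisopropylsilyloxy)phenyl]ethan-1-one | O=C(Cc1ccc(O[Si](C(C)C)(C(C)C)C(C)C)cc1)c1c(O[Si](C(C)C)(C(C)C)C(C)C)cc(O[Si](C(C)C)(C(C)C)C(C)C)cc1Br | intermediate
5 | potassium (Z)-enolate of 4 | [K+].[O-]/C(=C\c1ccc(O[Si](C(C)C)(C(C)C)C(C)C)cc1)c1c(O[Si](C(C)C)(C(C)C)C(C)C)cc(O[Si](C(C)C)(C(C)C)C(C)C)cc1Br | intermediate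
6 | (Z)-enol triflate of 4 | FC(F)(F)S(=O)(=O)O/C(=C\c1ccc(O[Si](C(C)C)(C(C)C)C(C)C)cc1)c1c(O[Si](C(C)C)(C(C)C)C(C)C)cc(O[Si](C(C)C)(C(C)C)C(C)C)cc1Br | intermediate
7 | 1-bromo-3,5-bis(triisopropylsilyloxy)benzene | Brc1cc(O[Si](C(C)C)(C(C)C)C(C)C)cc(O[Si](C(C)C)(C(C)C)C(C)C)c1 | intermediate
8 | 2-[3,5-bis(triisopropylsilyloxy)phenyl]-4,4,5,5-tetramethyl-1,3,2-dioxaborolane | CC1(C)OB(OC1(C)C)c1cc(O[Si](C(C)C)(C(C)C)C(C)C)cc(O[Si](C(C)C)(C(C)C)C(C)C)c1 | intermediate
9 | (E)-1-[2-bromo-4,6-bis(triisopropylsilyloxy)phenyl]-1-[3,5-bis(triisopropylsilyloxy)phenyl]-2-[4-(triisopropylsilyloxy)phenyl]ethene | Brc1cc(O[Si](C(C)C)(C(C)C)C(C)C)cc(O[Si](C(C)C)(C(C)C)C(C)C)c1/C(=C/c1ccc(O[Si](C(C)C)(C(C)C)C(C)C)cc1)c1cc(O[Si](C(C)C)(C(C)C)C(C)C)cc(O[Si](C(C)C)(C(C)C)C(C)C)c1 | intermediate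
10 | 2-(4-hydroxyphenyl)-N-methoxy-N-methylacetamide | CON(C)C(=O)Cc1ccc(O)cc1 | intermediate
11 | N-methoxy-N-methyl-2-[4-(triisopropylsilyloxy)phenyl]acetamide | CON(C)C(=O)Cc1ccc(O[Si](C(C)C)(C(C)C)C(C)C)cc1 | intermediate
12 | aryllithium from 9 (Li in place of Br) | [Li]c1cc(O[Si](C(C)C)(C(C)C)C(C)C)cc(O[Si](C(C)C)(C(C)C)C(C)C)c1/C(=C/c1ccc(O[Si](C(C)C)(C(C)C)C(C)C)cc1)c1cc(O[Si](C(C)C)(C(C)C)C(C)C)cc(O[Si](C(C)C)(C(C)C)C(C)C)c1 | intermediate
13 | tetrahedral lithium adduct of 12 and 11 (new centre not controlled, lost on collapse) | [Li]OC(Cc1ccc(O[Si](C(C)C)(C(C)C)C(C)C)cc1)(N(C)OC)c1cc(O[Si](C(C)C)(C(C)C)C(C)C)cc(O[Si](C(C)C)(C(C)C)C(C)C)c1/C(=C/c1ccc(O[Si](C(C)C)(C(C)C)C(C)C)cc1)c1cc(O[Si](C(C)C)(C(C)C)C(C)C)cc(O[Si](C(C)C)(C(C)C)C(C)C)c1 | intermediate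
14 | 1-{2-[(E)-1-[3,5-bis(triisopropylsilyloxy)phenyl]-2-[4-(triisopropylsilyloxy)phenyl]ethenyl]-3,5-bis(triisopropylsilyloxy)phenyl}-2-[4-(triisopropylsilyloxy)phenyl]ethan-1-one | O=C(Cc1ccc(O[Si](C(C)C)(C(C)C)C(C)C)cc1)c1cc(O[Si](C(C)C)(C(C)C)C(C)C)cc(O[Si](C(C)C)(C(C)C)C(C)C)c1/C(=C/c1ccc(O[Si](C(C)C)(C(C)C)C(C)C)cc1)c1cc(O[Si](C(C)C)(C(C)C)C(C)C)cc(O[Si](C(C)C)(C(C)C)C(C)C)c1 | intermediate
15 | potassium (Z)-enolate of 14 | [K+].[O-]/C(=C\c1ccc(O[Si](C(C)C)(C(C)C)C(C)C)cc1)c1cc(O[Si](C(C)C)(C(C)C)C(C)C)cc(O[Si](C(C)C)(C(C)C)C(C)C)c1/C(=C/c1ccc(O[Si](C(C)C)(C(C)C)C(C)C)cc1)c1cc(O[Si](C(C)C)(C(C)C)C(C)C)cc(O[Si](C(C)C)(C(C)C)C(C)C)c1 | intermediate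
16 | (Z)-enol triflate of 14 | FC(F)(F)S(=O)(=O)O/C(=C\c1ccc(O[Si](C(C)C)(C(C)C)C(C)C)cc1)c1cc(O[Si](C(C)C)(C(C)C)C(C)C)cc(O[Si](C(C)C)(C(C)C)C(C)C)c1/C(=C/c1ccc(O[Si](C(C)C)(C(C)C)C(C)C)cc1)c1cc(O[Si](C(C)C)(C(C)C)C(C)C)cc(O[Si](C(C)C)(C(C)C)C(C)C)c1 | intermediate
17 | 3-bromo-4-hydroxybenzaldehyde | O=Cc1ccc(O)c(Br)c1 | starting material
18 | 4-hydroxy-3-(4,4,5,5-tetramethyl-1,3,2-dioxaborolan-2-yl)benzaldehyde | O=Cc1ccc(O)c(c1)B1OC(C)(C)C(C)(C)O1 | intermediate
19 | hexakis(triisopropylsilyl) ether of 20 (ring A hydroxyl free; ring A cis to ring G, ring C trans to ring G') | O=Cc1ccc(O)c(c1)/C(=C\c1ccc(O[Si](C(C)C)(C(C)C)C(C)C)cc1)c1cc(O[Si](C(C)C)(C(C)C)C(C)C)cc(O[Si](C(C)C)(C(C)C)C(C)C)c1/C(=C/c1ccc(O[Si](C(C)C)(C(C)C)C(C)C)cc1)c1cc(O[Si](C(C)C)(C(C)C)C(C)C)cc(O[Si](C(C)C)(C(C)C)C(C)C)c1 | intermediate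
20 | 4-hydroxy-3-[(Z)-1-{2-[(E)-1-(3,5-dihydroxyphenyl)-2-(4-hydroxyphenyl)ethenyl]-3,5-dihydroxyphenyl}-2-(4-hydroxyphenyl)ethenyl]benzaldehyde | O=Cc1ccc(O)c(c1)/C(=C\c1ccc(O)cc1)c1cc(O)cc(O)c1/C(=C/c1ccc(O)cc1)c1cc(O)cc(O)c1 | intermediate
21 | p-quinone methide from protonation at C3 (C3 R; primed alkene intact) | O=Cc1ccc(O)c(c1)[C@@H](c1cc(O)cc(O)c1/C(=C/c1ccc(O)cc1)c1cc(O)cc(O)c1)C=C1C=CC(=O)C=C1 | intermediate
22 | mono-cyclised phenol: (2R,3R)-dihydrobenzofuran with ring B closed and the primed alkene intact | O=Cc1ccc2c(c1)[C@@H](c1cc(O)cc(O)c1/C(=C/c1ccc(O)cc1)c1cc(O)cc(O)c1)[C@H](c1ccc(O)cc1)O2 | intermediate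
23 | p-quinone methide from protonation of 22 at C3' (C3' R) | O=Cc1ccc2c(c1)[C@@H](c1cc(O)cc(O)c1[C@@H](c1cc(O)cc(O)c1)C=C1C=CC(=O)C=C1)[C@H](c1ccc(O)cc1)O2 | intermediate
24 | (2R,3R)-3-[(2R,3R)-3-(3,5-dihydroxyphenyl)-6-hydroxy-2-(4-hydroxyphenyl)-2,3-dihydro-1-benzofuran-4-yl]-2-(4-hydroxyphenyl)-2,3-dihydro-1-benzofuran-5-carbaldehyde | O=Cc1ccc2c(c1)[C@@H](c1cc(O)cc3c1[C@@H](c1cc(O)cc(O)c1)[C@H](c1ccc(O)cc1)O3)[C@H](c1ccc(O)cc1)O2 | target

**Step count and risks**

Total steps: 14. Longest linear sequence: 9 (steps 1, 2, 3, 6, 9, 10, 12, 13, 14).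

Steps most likely to fail:

1. Step 14. What may go wrong: too little facial discrimination in the proton transfer and ring closure; carbon attack of the second electron-rich alkene (or ring E) on the first quinone methide; re-ionisation of the product ethers with loss of enantiomeric purity. Fallback with known chemistry, setting out from 20 and returning at 24: an achiral sulfonic acid (p-TsOH·H2O, MeCN, rt) effects the known acid-mediated cycloisomerisation of 2-hydroxystilbenes under trans control and should give racemic 24, that is 24 together with its mirror image ent-24 F1, besides the racemic unlike diastereomer (2R*,3R*,2'S*,3'S*) F2. F2 would be removed by reversed-phase chromatography and F1 by preparative chromatography on a chiral stationary phase, which leaves 24. This answers a failure of enantiocontrol only; competing carbon attack would persist.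

2. Step 12. What may go wrong: transmetalation and reductive elimination at the congested trisubstituted vinylpalladium become so slow that protodeboronation of the ortho-hydroxyaryl boronate and hydrolysis of the triflate take over. Fallback, setting out from 9 and returning at 19, which moves the last C–C bond to the unhindered alkene terminus: aryllithium 12 (generated from 9 as in step 9) is acylated with N-methoxy-N-methylacetamide to the methyl ketone F3; KN(SiMe3)2 and PhNTf2 give the 1-arylvinyl triflate F4; Suzuki coupling with 18 gives the 1,1-diarylethylene F5, a less hindered coupling because the triflate carries no β-aryl group; Heck arylation of the terminal CH2 with (4-iodophenoxy)triisopropylsilane (Pd(OAc)2, tri(o-tolyl)phosphine, Et3N, DMF, 100 °C) then gives 19, possibly mixed with the unprimed (E)-isomer of 19 F6, which serves equally in steps 13 and 14.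

3. Step 9. What may go wrong: proton transfer from the acidic benzylic methylene of 11 to the hindered aryllithium, which would return the debrominated arene and unchanged amide instead of the ketone. Fallback, setting out from 9 and returning at 14, which replaces the organolithium by palladium catalysis: Stille coupling of 9 with tributyl(1-ethoxyvinyl)stannane (Pd(PPh3)4, toluene, 100 °C) gives the 1-ethoxyvinyl arene F7, which dilute HCl in THF hydrolyses to the methyl ketone F3; palladium-catalysed α-arylation of F3 with (4-bromophenoxy)triisopropylsilane (Pd(OAc)2, 2-dicyclohexylphosphino-2',4',6'-triisopropylbiphenyl, K3PO4, toluene, 90 °C) then gives 14.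

**Further compounds**

F1 | step 14 | ent-24, the (2S,3S,2'S,3'S) enantiomer | O=Cc1ccc2c(c1)[C@H](c1cc(O)cc3c1[C@H](c1cc(O)cc(O)c1)[C@@H](c1ccc(O)cc1)O3)[C@@H](c1ccc(O)cc1)O2
F2 | step 14 | unlike trans,trans diastereomer (2R*,3R*,2'S*,3'S*), racemic, one enantiomer drawn | O=Cc1ccc2c(c1)[C@@H](c1cc(O)cc3c1[C@H](c1cc(O)cc(O)c1)[C@@H](c1ccc(O)cc1)O3)[C@H](c1ccc(O)cc1)O2
F3 | step 12 | 1-{2-[(E)-1-[3,5-bis(triisopropylsilyloxy)phenyl]-2-[4-(triisopropylsilyloxy)phenyl]ethenyl]-3,5-bis(triisopropylsilyloxy)phenyl}ethan-1-one | CC(=O)c1cc(O[Si](C(C)C)(C(C)C)C(C)C)cc(O[Si](C(C)C)(C(C)C)C(C)C)c1/C(=C/c1ccc(O[Si](C(C)C)(C(C)C)C(C)C)cc1)c1cc(O[Si](C(C)C)(C(C)C)C(C)C)cc(O[Si](C(C)C)(C(C)C)C(C)C)c1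
F4 | step 12 | 1-arylvinyl triflate of F3 | C=C(OS(=O)(=O)C(F)(F)F)c1cc(O[Si](C(C)C)(C(C)C)C(C)C)cc(O[Si](C(C)C)(C(C)C)C(C)C)c1/C(=C/c1ccc(O[Si](C(C)C)(C(C)C)C(C)C)cc1)c1cc(O[Si](C(C)C)(C(C)C)C(C)C)cc(O[Si](C(C)C)(C(C)C)C(C)C)c1
F5 | step 12 | 1,1-diarylethylene: 4-hydroxy-3-(1-arylethenyl)benzaldehyde with the ring C aryl group of F3 | O=Cc1ccc(O)c(c1)C(=C)c1cc(O[Si](C(C)C)(C(C)C)C(C)C)cc(O[Si](C(C)C)(C(C)C)C(C)C)c1/C(=C/c1ccc(O[Si](C(C)C)(C(C)C)C(C)C)cc1)c1cc(O[Si](C(C)C)(C(C)C)C(C)C)cc(O[Si](C(C)C)(C(C)C)C(C)C)c1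
F6 | step 12 | unprimed (E)-isomer of 19 (ring A trans to ring G) | O=Cc1ccc(O)c(c1)/C(=C/c1ccc(O[Si](C(C)C)(C(C)C)C(C)C)cc1)c1cc(O[Si](C(C)C)(C(C)C)C(C)C)cc(O[Si](C(C)C)(C(C)C)C(C)C)c1/C(=C/c1ccc(O[Si](C(C)C)(C(C)C)C(C)C)cc1)c1cc(O[Si](C(C)C)(C(C)C)C(C)C)cc(O[Si](C(C)C)(C(C)C)C(C)C)c1
F7 | step 9 | 1-ethoxyvinyl arene from 9 (CH2=C(OEt) in place of Br) | CCOC(=C)c1cc(O[Si](C(C)C)(C(C)C)C(C)C)cc(O[Si](C(C)C)(C(C)C)C(C)C)c1/C(=C/c1ccc(O[Si](C(C)C)(C(C)C)C(C)C)cc1)c1cc(O[Si](C(C)C)(C(C)C)C(C)C)cc(O[Si](C(C)C)(C(C)C)C(C)C)c1
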